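**Plan**

- Retrosynthesis: the ring-A benzyl ether and the two arm ether bonds (ArO–C8, with the C7 carbinols traced back to ketones) are cut first. This leaves a bisphenol core and an (S)-lactate-derived α-tosyloxy ketone. The core is then cut at O1–C5, at C5–aryl(B), at C4–CH3 and at C2–C3.
- Forward: crotylboration of the ring-A aldehyde joins C2–C3, a γ-lactone carries the C4 methylation, and ring B enters as an aryl ketone at C5. The tetrahydrofuran, the only ring formed in the core, is closed at O1–C5, and the two arms are attached last.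
- Enabling feature: C2 (ring A) and C5 (ring B) both carry aryl cis to the methyl on C3 and C4. C5 is a secondary benzylic carbon bonded to O1, so this contra-thermodynamic cis pair can be set by backside attack of the C2 oxygen on an open-chain C5 sulfonate. This works only if the para oxygen of ring B is a tosylate and cannot assist ionisation.
- Stereochemistry: C2/C3 come from reagent-controlled (Z)-crotylboration and C4 from substrate-controlled lactone methylation. C5 comes from CBS reduction followed by inversion in the ring closure. Arm C8 comes from (S)-lactate with inversion and arm C7 from Felkin–Anh reduction.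

Key step: step 12

Remark (numbering): O1 and C2–C5 are the tetrahydrofuran atoms of the target (ring A = 3-hydroxy-4-alkoxyphenyl on C2, ring B = 3-methoxy-4-alkoxyphenyl on C5). These locants are also used for the open-chain intermediates, and C7/C8 are the carbinol and ether carbons of each arm.
Assumption: 25 is used as its commercial THF solution, and 12 is carried into step 8 without purification because it can revert to the lactone.

**Route**

Step 1
Reactants: 1 3,4-dihydroxybenzaldehyde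
Product: 2 4-formyl-2-hydroxyphenyl 4-methylbenzenesulfonate
Conditions: TsCl (1.0 equiv), Et3N (1.05 equiv), THF, 0 °C
Reagents that add atoms: 4-toluenesulfonyl chloride, Cc1ccc(S(=O)(=O)Cl)cc1
Why: Regioselective O-sulfonylation: with one equivalent of base only the more acidic 4-hydroxyl (para to the formyl group) is deprotonated, so its phenoxide should be the one that is tosylated.

Step 2
Reactants: 2 4-formyl-2-hydroxyphenyl 4-methylbenzenesulfonate
Product: 3 2-(benzyloxy)-4-formylphenyl 4-methylbenzenesulfonate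
Conditions: BnBr, K2CO3, DMF, rt
Reagents that add atoms: benzyl bromide, BrCc1ccccc1
Why: Williamson ether synthesis at the remaining phenol under carbonate conditions that leave the aryl tosylate and the aldehyde untouched.

Step 3
Reactants: 3 2-(benzyloxy)-4-formylphenyl 4-methylbenzenesulfonate; 4 cis-but-2-ene
Product: 6 2-(benzyloxy)-4-[(1S,2R)-1-hydroxy-2-methylbut-3-en-1-yl]phenyl 4-methylbenzenesulfonate, via borinate ester 5 (not isolated)
Conditions: 4, KOt-Bu, n-BuLi, THF, −78 → −45 °C; (−)-Ipc2BOMe [from (+)-α-pinene], −78 °C; BF3·OEt2, then 3, −78 °C; HOCH2CH2NH2, rt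
Reagents that add atoms: none
Why: Brown asymmetric (Z)-crotylboration: allyl transfer through a closed chair transition state should convert the Z geometry into the 1,2-syn pair, and the isopinocampheyl groups derived from (+)-α-pinene should direct the reagent to the Si face of the aldehyde, which sets C2 (S) and C3 (R).

Step 4
Reactants: 6 2-(benzyloxy)-4-[(1S,2R)-1-hydroxy-2-methylbut-3-en-1-yl]phenyl 4-methylbenzenesulfonate
Product: 8 2-(benzyloxy)-4-[(1S,2R)-1,4-dihydroxy-2-methylbutyl]phenyl 4-methylbenzenesulfonate, via alkyl-9-BBN borane 7 (not isolated)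
Conditions: 9-BBN (2.5 equiv), THF, 0 °C → rt; then NaBO3·4H2O, H2O, rt
Reagents that add atoms: sodium perborate, O=BO[O-].[Na+]
Why: Anti-Markovnikov hydroboration–oxidation: 9-BBN should place boron only on the terminal alkene carbon, and the mild perborate oxidation replaces it by hydroxyl without touching the aryl tosylate or a stereocentre.

Step 5
Reactants: 8 2-(benzyloxy)-4-[(1S,2R)-1,4-dihydroxy-2-methylbutyl]phenyl 4-methylbenzenesulfonate
Product: 9 2-(benzyloxy)-4-[(2S,3R)-3-methyl-5-oxotetrahydrofuran-2-yl]phenyl 4-methylbenzenesulfonate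
Conditions: TEMPO (0.2 equiv), PhI(OAc)2 (2.5 equiv), CH2Cl2, rt
Reagents that add atoms: none
Why: TEMPO/PhI(OAc)2 oxidative lactonisation: the primary alcohol is oxidised preferentially, the aldehyde is captured by the benzylic hydroxyl as a lactol and this is oxidised on to the γ-lactone, so no stereocentre is touched.

Step 6
Reactants: 9 2-(benzyloxy)-4-[(2S,3R)-3-methyl-5-oxotetrahydrofuran-2-yl]phenyl 4-methylbenzenesulfonate
Product: 11 2-(benzyloxy)-4-[(2S,3R,4R)-3,4-dimethyl-5-oxotetrahydrofuran-2-yl]phenyl 4-methylbenzenesulfonate, via lithium enolate 10 (not isolated)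
Conditions: LiHMDS (1.1 equiv), THF, −78 °C; MeI (3 equiv), −78 → −40 °C
Reagents that add atoms: iodomethane, CI
Why: Diastereoselective lactone enolate alkylation: the C3 methyl and the C2 aryl sit on the same face of the ring, so iodomethane should enter from the opposite face and set C4 (R) with the two methyl groups trans.

Step 7
Reactants: 11 2-(benzyloxy)-4-[(2S,3R,4R)-3,4-dimethyl-5-oxotetrahydrofuran-2-yl]phenyl 4-methylbenzenesulfonate
Product: 12 2-(benzyloxy)-4-[(1S,2R,3R)-1-hydroxy-4-[methoxy(methyl)amino]-2,3-dimethyl-4-oxobutyl]phenyl 4-methylbenzenesulfonate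
Conditions: MeNHOMe·HCl (3 equiv), AlMe3 (3 equiv), CH2Cl2, 0 °C → rt; aq. Rochelle salt; crude product used at once
Reagents that add atoms: N,O-dimethylhydroxylamine hydrochloride, CNOC.Cl
Why: Weinreb aminolysis of a lactone with the aluminium amide, an acyl substitution that leaves C2, C3 and C4 unchanged and frees the C2 hydroxyl.

Step 8
Reactants: 12 2-(benzyloxy)-4-[(1S,2R,3R)-1-hydroxy-4-[methoxy(methyl)amino]-2,3-dimethyl-4-oxobutyl]phenyl 4-methylbenzenesulfonate
Product: 13 2-(benzyloxy)-4-[(1S,2R,3R)-4-[methoxy(methyl)amino]-2,3-dimethyl-4-oxo-1-(triethylsilyloxy)butyl]phenyl 4-methylbenzenesulfonate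
Conditions: TESCl (1.5 equiv), imidazole (3 equiv), DMAP (cat.), DMF, 0 °C → rt
Reagents that add atoms: chlorotriethylsilane, CC[Si](Cl)(CC)CC
Why: Silyl ether formation at the only hydroxyl, which marks the C2 oxygen as the future ring oxygen before the second carbinol exists.

Step 9
Reactants: 14 4-bromo-2-methoxyphenol
Product: 15 4-bromo-2-methoxyphenyl 4-methylbenzenesulfonate
Conditions: TsCl, Et3N, DMAP (cat.), CH2Cl2, 0 °C → rt
Reagents that add atoms: 4-toluenesulfonyl chloride, Cc1ccc(S(=O)(=O)Cl)cc1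
Why: O-sulfonylation of the phenol; the tosylate is the electron-withdrawing mask that ring B needs in the ring closure.

Step 10
Reactants: 15 4-bromo-2-methoxyphenyl 4-methylbenzenesulfonate; 13 2-(benzyloxy)-4-[(1S,2R,3R)-4-[methoxy(methyl)amino]-2,3-dimethyl-4-oxo-1-(triethylsilyloxy)butyl]phenyl 4-methylbenzenesulfonate
Product: 17 2-(benzyloxy)-4-[(1S,2R,3R)-4-[3-methoxy-4-(tosyloxy)phenyl]-2,3-dimethyl-4-oxo-1-(triethylsilyloxy)butyl]phenyl 4-methylbenzenesulfonate, via arylmagnesium chloride 16 (not isolated)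
Conditions: 15 (1.6 equiv), i-PrMgCl·LiCl (1.5 equiv), THF, 0 °C → rt; then 13, 0 °C → rt; aq. NH4Cl
Reagents that add atoms: none
Why: Bromine–magnesium exchange with the turbo-Grignard reagent followed by Weinreb ketone synthesis: the chelated tetrahedral adduct should stop at the ketone stage and protect the α-stereocentre C4 from enolisation until work-up.

Step 11
Reactants: 17 2-(benzyloxy)-4-[(1S,2R,3R)-4-[3-methoxy-4-(tosyloxy)phenyl]-2,3-dimethyl-4-oxo-1-(triethylsilyloxy)butyl]phenyl 4-methylbenzenesulfonate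
Product: 18 2-(benzyloxy)-4-[(1S,2R,3R,4R)-4-hydroxy-4-[3-methoxy-4-(tosyloxy)phenyl]-2,3-dimethyl-1-(triethylsilyloxy)butyl]phenyl 4-methylbenzenesulfonate
Conditions: Me-CBS (0.2 equiv, whichever enantiomer gives the (R)-carbinol at C5), BH3·SMe2 (1.0 equiv), THF, −20 °C; MeOH quench
Reagents that add atoms: none
Why: Corey–Bakshi–Shibata reduction: with the aryl group as the large substituent the oxazaborolidine of the required handedness should deliver hydride to give the (R)-carbinol at C5, the same sense as the Felkin–Anh preference (hydride anti to the branched C3 residue), so hydroxyl and C4 methyl end up anti.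

Step 12
Reactants: 18 2-(benzyloxy)-4-[(1S,2R,3R,4R)-4-hydroxy-4-[3-methoxy-4-(tosyloxy)phenyl]-2,3-dimethyl-1-(triethylsilyloxy)butyl]phenyl 4-methylbenzenesulfonate
Product: 21 2-(benzyloxy)-4-[(2S,3R,4R,5S)-5-[3-methoxy-4-(tosyloxy)phenyl]-3,4-dimethyltetrahydrofuran-2-yl]phenyl 4-methylbenzenesulfonate, via benzylic mesylate 19 (not isolated), via ammonium alkoxide 20 (not isolated)
Conditions: Ms2O (1.5 equiv), i-Pr2NEt (3 equiv), CH2Cl2, −20 °C; then TBAF (1 M in THF, 3 equiv), −20 → 0 °C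
Reagents that add atoms: none
Why: Chloride-free sulfonylation of the free C5 carbinol gives mesylate 19, fluoride then cleaves the Si–O bond, and the liberated C2 alkoxide 20 displaces the mesylate from the backside in an intramolecular Williamson-type SN2 reaction that forms O1–C5. The closest known reaction type is the cyclodehydration of 1,4-diols through a benzylic sulfonate that is displaced with inversion. The ring closes in the 5-exo-tet mode. C5 is the only centre that changes: the SN2 trajectory inverts it from R to S, whereas C2, C3 and C4 come unchanged from the open chain, which places the ring-B aryl cis to the C4 methyl. The step needs SN2 to outrun ionisation and E2: the para tosyloxy group on ring B (an acceptor in place of a donor oxygen) destabilises the benzylic cation, the absence of chloride excludes a double inversion via a benzylic chloride, and the unsolvated alkoxide closes a five-membered ring at low temperature faster than it can act as an external base.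

Step 13
Reactants: 21 2-(benzyloxy)-4-[(2S,3R,4R,5S)-5-[3-methoxy-4-(tosyloxy)phenyl]-3,4-dimethyltetrahydrofuran-2-yl]phenyl 4-methylbenzenesulfonate
Product: 22 2-(benzyloxy)-4-[(2S,3R,4R,5S)-5-(4-hydroxy-3-methoxyphenyl)-3,4-dimethyltetrahydrofuran-2-yl]phenol
Conditions: KOH (10 equiv), MeOH/THF 1:1, 60 °C; neutralise with aq. NH4Cl
Reagents that add atoms: none
Why: Alkaline cleavage of both aryl sulfonates by hydroxide attack at sulfur; the tetrahydrofuran, its stereocentres and the benzyl ether are stable to base, and acid is avoided from here on because C2 and C5 are now flanked by electron-rich aryl groups.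

Step 14
Reactants: 23 ethyl (S)-lactate
Product: 24 (S)-2-hydroxy-N-methoxy-N-methylpropanamide
Conditions: MeNHOMe·HCl (2.5 equiv), i-PrMgCl (5 equiv), THF, −20 → 0 °C
Reagents that add atoms: N,O-dimethylhydroxylamine hydrochloride, CNOC.Cl
Why: Ester aminolysis with the magnesium amide of N,O-dimethylhydroxylamine; the lactate centre, carried as its magnesium alkoxide, should not enolise.

Step 15
Reactants: 24 (S)-2-hydroxy-N-methoxy-N-methylpropanamide; 25 (3,4-dimethoxyphenyl)magnesium bromide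
Product: 26 (S)-1-(3,4-dimethoxyphenyl)-2-hydroxypropan-1-one
Conditions: 25 (3 equiv), THF, 0 °C → rt; aq. NH4Cl
Reagents that add atoms: none
Why: Weinreb ketone synthesis on the unprotected hydroxy amide: the first equivalent of Grignard reagent forms the alkoxide, the second adds, and the chelated adduct releases the ketone only on work-up, so the (S) centre should be kept.

Step 16
Reactants: 26 (S)-1-(3,4-dimethoxyphenyl)-2-hydroxypropan-1-one
Product: 27 (S)-1-(3,4-dimethoxyphenyl)-1-oxopropan-2-yl 4-methylbenzenesulfonate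
Conditions: TsCl (1.3 equiv), Et3N (2 equiv), DMAP (cat.), CH2Cl2, 0 °C
Reagents that add atoms: 4-toluenesulfonyl chloride, Cc1ccc(S(=O)(=O)Cl)cc1
Why: O-sulfonylation of the secondary alcohol without breaking its C–O bond (retention), giving a carbonyl-activated SN2 electrophile.

Step 17
Reactants: 22 2-(benzyloxy)-4-[(2S,3R,4R,5S)-5-(4-hydroxy-3-methoxyphenyl)-3,4-dimethyltetrahydrofuran-2-yl]phenol; 27 (S)-1-(3,4-dimethoxyphenyl)-1-oxopropan-2-yl 4-methylbenzenesulfonate
Product: 28 (2R)-2-[2-(benzyloxy)-4-[(2S,3R,4R,5S)-5-[4-[[(2R)-1-(3,4-dimethoxyphenyl)-1-oxopropan-2-yl]oxy]-3-methoxyphenyl]-3,4-dimethyltetrahydrofuran-2-yl]phenoxy]-1-(3,4-dimethoxyphenyl)propan-1-one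
Conditions: 27 (2.4 equiv), Cs2CO3 (3 equiv), DMF, 0 °C → rt
Reagents that add atoms: none
Why: Twofold Williamson ether synthesis: each phenoxide displaces the α-keto tosylate by SN2 with inversion, (S) to (R), and the weak carbonate base at low temperature should limit enolisation of the α-aryloxy ketones.

Step 18
Reactants: 28 the bis(α-aryloxy ketone) from step 17
Product: 29 (1R,2R)-2-[2-(benzyloxy)-4-[(2S,3R,4R,5S)-5-[4-[[(1R,2R)-1-(3,4-dimethoxyphenyl)-1-hydroxypropan-2-yl]oxy]-3-methoxyphenyl]-3,4-dimethyltetrahydrofuran-2-yl]phenoxy]-1-(3,4-dimethoxyphenyl)propan-1-ol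
Conditions: polymer-supported borohydride (Amberlite IRA-400, BH4− form, excess), MeOH, 0 °C → rt
Reagents that add atoms: none
Why: Felkin–Anh-controlled borohydride reduction of the two α-aryloxy ketones: with a non-chelating ammonium counter-ion hydride should add anti to the aryloxy group and give the syn (threo) (1R,2R) carbinol in each arm.

Step 19
Reactants: 29 O-benzyl manassantin B1 (the diol from step 18)
Product: 30 manassantin B1
Conditions: H2 (1 atm), 10% Pd/C, EtOAc, rt, stopped at full conversion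
Reagents that add atoms: none
Why: Catalytic hydrogenolysis of the aryl benzyl ether, which in neutral ethyl acetate should be much faster than cleavage of the benzylic C–O bonds of the tetrahydrofuran or of the two carbinols.

**Compound list**

1 | 3,4-dihydroxybenzaldehyde | O=Cc1ccc(O)c(O)c1 | starting material
2 | 4-formyl-2-hydroxyphenyl 4-methylbenzenesulfonate | Cc1ccc(S(=O)(=O)Oc2ccc(C=O)cc2O)cc1 | intermediate
3 | 2-(benzyloxy)-4-formylphenyl 4-methylbenzenesulfonate | Cc1ccc(S(=O)(=O)Oc2ccc(C=O)cc2OCc2ccccc2)cc1 | intermediate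
4 | cis-but-2-ene | C/C=C\C | starting material
5 | 2-(benzyloxy)-4-[(1S,2R)-1-(diisopinocampheylboryloxy)-2-methylbut-3-en-1-yl]phenyl 4-methylbenzenesulfonate | Cc1ccc(S(=O)(=O)Oc2ccc([C@@H](OB([C@@H]3C[C@@H]4C[C@H]([C@H]3C)C4(C)C)[C@@H]3C[C@@H]4C[C@H]([C@H]3C)C4(C)C)[C@H](C)C=C)cc2OCc2ccccc2)cc1 | intermediate (not isolated)
6 | 2-(benzyloxy)-4-[(1S,2R)-1-hydroxy-2-methylbut-3-en-1-yl]phenyl 4-methylbenzenesulfonate | Cc1ccc(S(=O)(=O)Oc2ccc([C@@H](O)[C@H](C)C=C)cc2OCc2ccccc2)cc1 | intermediate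
7 | 2-(benzyloxy)-4-[(1S,2R)-4-(9-borabicyclo[3.3.1]nonan-9-yl)-1-hydroxy-2-methylbutyl]phenyl 4-methylbenzenesulfonate | Cc1ccc(S(=O)(=O)Oc2ccc([C@@H](O)[C@H](C)CCB3C4CCCC3CCC4)cc2OCc2ccccc2)cc1 | intermediate (not isolated)
8 | 2-(benzyloxy)-4-[(1S,2R)-1,4-dihydroxy-2-methylbutyl]phenyl 4-methylbenzenesulfonate | Cc1ccc(S(=O)(=O)Oc2ccc([C@@H](O)[C@H](C)CCO)cc2OCc2ccccc2)cc1 | intermediate
9 | 2-(benzyloxy)-4-[(2S,3R)-3-methyl-5-oxotetrahydrofuran-2-yl]phenyl 4-methylbenzenesulfonate (aryl and methyl cis) | Cc1ccc(S(=O)(=O)Oc2ccc([C@H]3OC(=O)C[C@H]3C)cc2OCc2ccccc2)cc1 | intermediate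
10 | lithium (4R,5S)-5-[3-(benzyloxy)-4-(tosyloxy)phenyl]-4-methyl-4,5-dihydrofuran-2-olate | Cc1ccc(S(=O)(=O)Oc2ccc([C@H]3OC(O[Li])=C[C@H]3C)cc2OCc2ccccc2)cc1 | intermediate (not isolated)
11 | 2-(benzyloxy)-4-[(2S,3R,4R)-3,4-dimethyl-5-oxotetrahydrofuran-2-yl]phenyl 4-methylbenzenesulfonate (2,3-cis, 3,4-trans) | Cc1ccc(S(=O)(=O)Oc2ccc([C@H]3OC(=O)[C@H](C)[C@H]3C)cc2OCc2ccccc2)cc1 | intermediate
12 | 2-(benzyloxy)-4-[(1S,2R,3R)-1-hydroxy-4-[methoxy(methyl)amino]-2,3-dimethyl-4-oxobutyl]phenyl 4-methylbenzenesulfonate | Cc1ccc(S(=O)(=O)Oc2ccc([C@@H](O)[C@H](C)[C@@H](C)C(=O)N(C)OC)cc2OCc2ccccc2)cc1 | intermediate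
13 | 2-(benzyloxy)-4-[(1S,2R,3R)-4-[methoxy(methyl)amino]-2,3-dimethyl-4-oxo-1-(triethylsilyloxy)butyl]phenyl 4-methylbenzenesulfonate | Cc1ccc(S(=O)(=O)Oc2ccc([C@@H](O[Si](CC)(CC)CC)[C@H](C)[C@@H](C)C(=O)N(C)OC)cc2OCc2ccccc2)cc1 | intermediate
14 | 4-bromo-2-methoxyphenol | COc1cc(Br)ccc1O | starting material
15 | 4-bromo-2-methoxyphenyl 4-methylbenzenesulfonate | COc1cc(Br)ccc1OS(=O)(=O)c1ccc(C)cc1 | intermediate
16 | [3-methoxy-4-(tosyloxy)phenyl]magnesium chloride (LiCl adduct) | COc1cc([Mg]Cl)ccc1OS(=O)(=O)c1ccc(C)cc1 | intermediate (not isolated)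
17 | 2-(benzyloxy)-4-[(1S,2R,3R)-4-[3-methoxy-4-(tosyloxy)phenyl]-2,3-dimethyl-4-oxo-1-(triethylsilyloxy)butyl]phenyl 4-methylbenzenesulfonate | Cc1ccc(S(=O)(=O)Oc2ccc([C@@H](O[Si](CC)(CC)CC)[C@H](C)[C@@H](C)C(=O)c3ccc(OS(=O)(=O)c4ccc(C)cc4)c(OC)c3)cc2OCc2ccccc2)cc1 | intermediate
18 | 2-(benzyloxy)-4-[(1S,2R,3R,4R)-4-hydroxy-4-[3-methoxy-4-(tosyloxy)phenyl]-2,3-dimethyl-1-(triethylsilyloxy)butyl]phenyl 4-methylbenzenesulfonate | Cc1ccc(S(=O)(=O)Oc2ccc([C@@H](O[Si](CC)(CC)CC)[C@H](C)[C@@H](C)[C@@H](O)c3ccc(OS(=O)(=O)c4ccc(C)cc4)c(OC)c3)cc2OCc2ccccc2)cc1 | intermediate (key-step precursor)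
19 | 2-(benzyloxy)-4-[(1S,2R,3R,4R)-4-(methanesulfonyloxy)-4-[3-methoxy-4-(tosyloxy)phenyl]-2,3-dimethyl-1-(triethylsilyloxy)butyl]phenyl 4-methylbenzenesulfonate | Cc1ccc(S(=O)(=O)Oc2ccc([C@@H](O[Si](CC)(CC)CC)[C@H](C)[C@@H](C)[C@@H](OS(C)(=O)=O)c3ccc(OS(=O)(=O)c4ccc(C)cc4)c(OC)c3)cc2OCc2ccccc2)cc1 | intermediate (not isolated)
20 | tetrabutylammonium (1S,2R,3R,4R)-1-[3-(benzyloxy)-4-(tosyloxy)phenyl]-4-(methanesulfonyloxy)-4-[3-methoxy-4-(tosyloxy)phenyl]-2,3-dimethylbutan-1-olate | Cc1ccc(S(=O)(=O)Oc2ccc([C@@H]([O-])[C@H](C)[C@@H](C)[C@@H](OS(C)(=O)=O)c3ccc(OS(=O)(=O)c4ccc(C)cc4)c(OC)c3)cc2OCc2ccccc2)cc1.CCCC[N+](CCCC)(CCCC)CCCC | intermediate (not isolated)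
21 | 2-(benzyloxy)-4-[(2S,3R,4R,5S)-5-[3-methoxy-4-(tosyloxy)phenyl]-3,4-dimethyltetrahydrofuran-2-yl]phenyl 4-methylbenzenesulfonate | Cc1ccc(S(=O)(=O)Oc2ccc([C@H]3O[C@H](c4ccc(OS(=O)(=O)c5ccc(C)cc5)c(OC)c4)[C@H](C)[C@H]3C)cc2OCc2ccccc2)cc1 | intermediate (key-step product)
22 | 2-(benzyloxy)-4-[(2S,3R,4R,5S)-5-(4-hydroxy-3-methoxyphenyl)-3,4-dimethyltetrahydrofuran-2-yl]phenol | Oc1ccc([C@H]2O[C@H](c3ccc(O)c(OC)c3)[C@H](C)[C@H]2C)cc1OCc1ccccc1 | intermediate
23 | ethyl (S)-lactate | CCOC(=O)[C@H](C)O | starting material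
24 | (S)-2-hydroxy-N-methoxy-N-methylpropanamide | CON(C)C(=O)[C@H](C)O | intermediate
25 | (3,4-dimethoxyphenyl)magnesium bromide (THF solution) | COc1ccc([Mg]Br)cc1OC | starting material
26 | (S)-1-(3,4-dimethoxyphenyl)-2-hydroxypropan-1-one | COc1ccc(C(=O)[C@H](C)O)cc1OC | intermediate
27 | (S)-1-(3,4-dimethoxyphenyl)-1-oxopropan-2-yl 4-methylbenzenesulfonate | COc1ccc(C(=O)[C@H](C)OS(=O)(=O)c2ccc(C)cc2)cc1OC | intermediate
28 | (2R)-2-[2-(benzyloxy)-4-[(2S,3R,4R,5S)-5-[4-[[(2R)-1-(3,4-dimethoxyphenyl)-1-oxopropan-2-yl]oxy]-3-methoxyphenyl]-3,4-dimethyltetrahydrofuran-2-yl]phenoxy]-1-(3,4-dimethoxyphenyl)propan-1-one | COc1ccc(C(=O)[C@@H](C)Oc2ccc([C@H]3O[C@H](c4ccc(O[C@H](C)C(=O)c5ccc(OC)c(OC)c5)c(OC)c4)[C@H](C)[C@H]3C)cc2OCc2ccccc2)cc1OC | intermediate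
29 | (1R,2R)-2-[2-(benzyloxy)-4-[(2S,3R,4R,5S)-5-[4-[[(1R,2R)-1-(3,4-dimethoxyphenyl)-1-hydroxypropan-2-yl]oxy]-3-methoxyphenyl]-3,4-dimethyltetrahydrofuran-2-yl]phenoxy]-1-(3,4-dimethoxyphenyl)propan-1-ol | COc1ccc([C@@H](O)[C@@H](C)Oc2ccc([C@H]3O[C@H](c4ccc(O[C@H](C)[C@H](O)c5ccc(OC)c(OC)c5)c(OC)c4)[C@H](C)[C@H]3C)cc2OCc2ccccc2)cc1OC | intermediate
30 | manassantin B1 | COc1ccc([C@@H](O)[C@@H](C)Oc2ccc([C@H]3O[C@H](c4ccc(O[C@H](C)[C@H](O)c5ccc(OC)c(OC)c5)c(OC)c4)[C@H](C)[C@H]3C)cc2O)cc1OC | target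

**Step count and risks**

Total: 19 steps. Longest linear sequence: 15 steps (1–8, 10–13, 17–19).

Steps most likely to fail:

(a) Step 12. The benzylic mesylate may ionise, or lose a proton from C4 (E2), faster than it is displaced, so that C5 is scrambled or a styrene forms. The fallback forms the C5–aryl bond on a preformed ring instead of the O1–C5 bond. It sets out from lactone 11: DIBAL-H (CH2Cl2, −78 °C) should give lactol F1, and benzenesulfinic acid with CaCl2 should convert this into the 2-phenylsulfonyl tetrahydrofuran F2. The arylzinc bromide F3, made from 16 and ZnBr2, would then add to the oxocarbenium ion released from F2. The nucleophile should enter trans to the C3 methyl and the C2 aryl (inside attack on the envelope) and therefore cis to the C4 methyl, and the route is rejoined at 21.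

(b) Step 10. The bromine–magnesium exchange may stall, the arylmagnesium may attack a sulfonate ester, or addition to the hindered amide may stop short. The fallback carries the ring-B oxygen as a silyl ether through the organometallic step. It sets out from 14: TBSCl/imidazole should give silyl ether F4, and Br/Li exchange (n-BuLi, THF, −78 °C) the aryllithium F5, which adds to 13 to give ketone F6. K2CO3 in MeOH should remove only the phenolic silyl group to give phenol F7, and TsCl/Et3N then returns to the route at 17.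

(c) Step 7. The hydroxy amide may close back to the lactone during work-up or silylation, a ring closure favoured by the three ring substituents. The fallback opens the lactone with the carbon nucleophile itself. It sets out from 11: one equivalent of 16 at −78 °C should stop at the mono-adduct, hydroxy ketone F8 (in equilibrium with its cyclic hemiketal). TESCl/imidazole should then trap the open-chain form at the secondary hydroxyl, and the route is rejoined at 17, bypassing 12 and 13.

Further compounds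
F1 | step 12 | 2-(benzyloxy)-4-[(2S,3R,4R)-5-hydroxy-3,4-dimethyltetrahydrofuran-2-yl]phenyl 4-methylbenzenesulfonate (anomer mixture) | Cc1ccc(S(=O)(=O)Oc2ccc([C@H]3OC(O)[C@H](C)[C@H]3C)cc2OCc2ccccc2)cc1
F2 | step 12 | 2-(benzyloxy)-4-[(2S,3R,4R)-3,4-dimethyl-5-(phenylsulfonyl)tetrahydrofuran-2-yl]phenyl 4-methylbenzenesulfonate (anomer mixture) | Cc1ccc(S(=O)(=O)Oc2ccc([C@H]3OC(S(=O)(=O)c4ccccc4)[C@H](C)[C@H]3C)cc2OCc2ccccc2)cc1
F3 | step 12 | [3-methoxy-4-(tosyloxy)phenyl]zinc bromide | COc1cc([Zn]Br)ccc1OS(=O)(=O)c1ccc(C)cc1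
F4 | step 10 | (4-bromo-2-methoxyphenoxy)(tert-butyl)dimethylsilane | COc1cc(Br)ccc1O[Si](C)(C)C(C)(C)C
F5 | step 10 | [4-(tert-butyldimethylsilyloxy)-3-methoxyphenyl]lithium | COc1cc([Li])ccc1O[Si](C)(C)C(C)(C)C
F6 | step 10 | 2-(benzyloxy)-4-[(1S,2R,3R)-4-[4-(tert-butyldimethylsilyloxy)-3-methoxyphenyl]-2,3-dimethyl-4-oxo-1-(triethylsilyloxy)butyl]phenyl 4-methylbenzenesulfonate | Cc1ccc(S(=O)(=O)Oc2ccc([C@@H](O[Si](CC)(CC)CC)[C@H](C)[C@@H](C)C(=O)c3ccc(O[Si](C)(C)C(C)(C)C)c(OC)c3)cc2OCc2ccccc2)cc1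
F7 | step 10 | 2-(benzyloxy)-4-[(1S,2R,3R)-4-(4-hydroxy-3-methoxyphenyl)-2,3-dimethyl-4-oxo-1-(triethylsilyloxy)butyl]phenyl 4-methylbenzenesulfonate | Cc1ccc(S(=O)(=O)Oc2ccc([C@@H](O[Si](CC)(CC)CC)[C@H](C)[C@@H](C)C(=O)c3ccc(O)c(OC)c3)cc2OCc2ccccc2)cc1
F8 | step 7 | 2-(benzyloxy)-4-[(1S,2R,3R)-1-hydroxy-4-[3-methoxy-4-(tosyloxy)phenyl]-2,3-dimethyl-4-oxobutyl]phenyl 4-methylbenzenesulfonate (in equilibrium with its cyclic hemiketal) | Cc1ccc(S(=O)(=O)Oc2ccc([C@@H](O)[C@H](C)[C@@H](C)C(=O)c3ccc(OS(=O)(=O)c4ccc(C)cc4)c(OC)c3)cc2OCc2ccccc2)cc1
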